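## The problem

CNP0335239.1 is a longipinane diester. A verbenone-like bicyclo[3.1.1]heptenone (bridge C1–C11(=O)–C10=C9(Me)–C8) shares its cyclobutane C1–C2–C8–C7 with a seven-membered ring, whose chain C2(Me)–C3(O-senecioyl)–C4–C5(O-isovaleryl)–C6(Me)2–C7 spans the other face of the four-membered ring; these locants are used for every intermediate below. Of the six stereocentres, C1, C2, C7 and C8 are tied together by the ring system: once C7 and C8 are cis in a bicyclic precursor the cyclobutane can close in one way only, so C1 and the quaternary C2 need no control of their own. C3 and C5 are the opposite case. C2–C7 and the C2 methyl lie in a local mirror plane of the skeleton, and the two faces of a trigonal C3 or C5 differ only in whether the distant C11 carbonyl or the C9 methyl lies beyond them, so one centre must come from a reagent and the other from a 1,3-anti relay. Both carbinols are neopentyl and carry different acyl groups, so they must be told apart by the chemistry and not by sterics. A cation at C3 is cyclobutylcarbinyl and invites Wagner–Meerwein ring expansion, a β-acyloxy ketone eliminates easily, and the senecioate deconjugates under strong amine bases, so acidic unmasking steps and late strong-base steps are excluded. The key step is possible because the C11 ketone and the C3 oxygen are 1,4-related through the cyclobutane bond C1–C2: with C3 as a ketone, this bond joins two carbons that are each α to a carbonyl, the product of joining two enolates by oxidation.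

## Retrosynthesis

**Esters and carbinol centres (31 ⇒ 29 ⇒ 27 ⇒ 25).** The C3–O acyl bond is cut first, giving hydroxy ester 29 and acid chloride 30. 29 is the product of an Evans–Tishchenko reaction of β-hydroxy ketone 27 with aldehyde 28, a cut that removes the isovaleryl C–O bond and the C3–H bond together. This is preferred to reduction of a C3/C5 diketone or to a free anti-diol, because it relays C5 to C3 by intramolecular hydride delivery and leaves the two neopentyl oxygens already differentiated. The C5–O bond of 27 is then cut back to the enone 25 (conjugate borylation, oxidation). 25 has no stereocentre on the seven-membered ring; the forward step must choose between two locally equivalent faces, which only a chiral catalyst can do.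

**Cyclobutane (25 ⇒ 23).** The C1–C2 bond is cut, giving the cis-fused bicyclo[5.4.0]undecadienedione 23. Cutting two cyclobutane bonds at once ([2+2]) would remove more complexity per step, but it leaves either the seven-membered ring or its oxygen pattern to be built on the strained core. The single cut gives a precursor with only two stereocentres that matter (C7, C8) and all fifteen skeletal carbons in place. C4=C5 is kept as a plain alkene, not as a C5 enol ether. It blocks enolisation toward C4 equally well (C6 is quaternary), and it avoids two problems of the enol ether: the alkoxy group would have to sit on the more hindered oxygen of a 1,3-dione, and the least electrophilic carbonyl would later have to be reduced beside the C11 enone. The forward reaction needs double α′-deprotonation (bis-enolate 24) and an oxidant that joins C1 to C2 faster than either radical is lost.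

**Seven-membered ring (23 ⇒ 22 ⇒ 21).** The C11 carbonyl is removed (allylic oxidation in the forward sense), so that the enone, whose γ-carbon C8 is epimerisable, appears only one step before the kinetic deprotonation. C4=C5 of 22 is then cut by ring-closing metathesis to vinyl ketone 21. An aldol condensation for the same bond would have two enolisable sites; metathesis is unambiguous and neutral.

**Functional-group level (21 ⇒ 19 ⇒ 18 ⇒ 17 ⇒ 15 ⇒ 14).** The vinyl ketone comes from the C3 carboxyl (Weinreb amide 19 and Grignard reagent 20), the vinyl group on C6 from the C5 carboxyl (aldehyde 17, alkene 18). Diacid 14 is differentiated as mono-ester 15 because one carboxyl is α-tertiary and the other α-quaternary.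

**Both side-chain bonds (14 ⇒ 10).** C6–C7 and C2–C8 each join a carbon α to a carboxyl to an allylic ring carbon, the retron of the Ireland–Claisen rearrangement. Cutting both leads to the cis-diol diester 10, in which the tertiary ester is allylic and the secondary ester becomes allylic once the first shift has moved the alkene. Each shift is suprafacial, so the cis relationship of the two oxygens becomes the cis relationship of C6 and C2 on C7 and C8. A Diels–Alder route to the same relationship would need a dienophile carbonyl on C2 and a later 1,2-carbonyl transposition, and conjugate additions would give the trans isomer.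

**Diol and source of chirality (10 ⇒ 8 ⇒ 6 ⇒ 3 ⇒ 2 ⇒ 1).** The acyl groups come from anhydrides 9 and 7. The cis-diol 6 with its tertiary allylic hydroxyl comes from epoxy alcohol 3 (selenide opening, selenoxide elimination), 3 from allylic alcohol 2 by hydroxyl-directed epoxidation, and 2 from enone 1 by Corey–Bakshi–Shibata reduction. This reduction is the only external source of chirality before the borylation.

## Roads not taken

Alternative 1: The cut is through two cyclobutane bonds, C1–C7 and C2–C8. In the forward sense an acyclic trienoyl chloride A2 is dehydrochlorinated by a tertiary amine to vinylketene A3, whose ketene C=C adds across the central trisubstituted alkene and gives bicyclo[3.1.1]heptenone A1 in one step.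
- Merits: both rings of the bicyclic core and the quaternary C2 arise together from a farnesoic-acid-like chain. Crossed intramolecular ketene–alkene cycloadditions of geranic-acid-type chlorides are well established, so the cyclobutane-forming event is better precedented here than the oxidative coupling of 24.
- Weak points: A1 has C7 as a cyclobutanone carbonyl, whereas the target needs C7 as a methine bonded to the quaternary C6. The seven-membered ring must therefore be closed by a C6–C7 bond at a neopentyl cyclobutanone and C7 then deoxygenated. A cation- or ene-type closure of the prenyl arm would bond C5, not C6. The C5 oxygen and the C11 carbonyl are also still missing, and one remote silyloxy centre must steer the facial course of the cycloaddition.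
- Comparison: this road is stronger in rings formed per step and in precedent for the four-membered ring. The chosen plan has no C–C bond left to make at the strained core after 25, and reaches the C3/C5 oxygen pattern in three steps from there.

Alternative 2: The cut is C3–C4 and C4–C5, that is, insertion of C4. Nor-ketone A5, a copaane-type tricycle with a six-membered ring, is enol-silylated at C3, cyclopropanated with a zinc carbenoid and opened oxidatively with an iron salt, which gives cycloheptenone A4.
- Merits: the ring expansion is reliable and regiochemically fixed, since only the C5 side of the ketone can enolise. A4 is the dioxolane, 9,10-dihydro counterpart of 25, so the borylation and Evans–Tishchenko endgame would apply unchanged.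
- Weak points: A5 already contains the cyclobutane and five stereocentres. Its own synthesis is the real problem, and the four-membered ring must still be made by some other key reaction. After the expansion the dioxolane must be removed and C9=C10 introduced.
- Comparison: the key step itself is safer than the coupling of 24, but the difficulty is moved, not solved, and the route is longer. The chosen plan makes the cyclobutane last, on a flexible bicycle assembled from simple acyl fragments.

Alternative 3: The cut is C1–C7, C6–C7 and C2–C8 in one cationic cascade. A longipinene synthase ionises farnesyl diphosphate A7 and releases α-longipinene A6.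
- Merits: the whole skeleton with its four ring stereocentres forms in one step from a fermentable C15 feedstock. No chemical route can match this for the carbon framework.
- Weak points: A6 is a hydrocarbon. The C11 ketone is within reach by allylic oxidation, but C3 and C5 are unactivated methylenes of a locally symmetric ring. No chemical C–H oxidation distinguishes C3, C4 and C5 or their faces, so two engineered oxygenases would be needed as well as a synthase of the right enantiomeric series.
- Comparison: with such enzymes in hand this would be the shortest route. The chosen plan gives up skeletal step economy in exchange for oxygen atoms placed by design, since C3 and C5 are functionalised from 21 onward.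

Key step: step 14

Assumptions:
- C2 arises in step 6 as a mixture of epimers, becomes trigonal in 24 and is fixed in step 14; it is left open in the names and SMILES of 11–23.
- The (R,SP) antipode of the Josiphos ligand is taken to deliver boron to the C5 face syn to C8; the substrate is unbiased, so the mirror-image ligand is used if a trial on 25 shows the opposite sense.

## Steps

Step 1
Reactants: 1 2-methylcyclohex-2-en-1-one
Product: 2 (S)-2-methylcyclohex-2-en-1-ol
Conditions: (R)-2-methyl-CBS-oxazaborolidine (10 mol %), catecholborane (1.5 equiv), toluene, −78 °C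
Reagents that add atoms: none
Why: Corey–Bakshi–Shibata reduction; the 2-methylvinyl arm acts as the large group, so the (R)-catalyst should deliver hydride to the face that gives the (S)-carbinol (future C10), and 1,2-reduction is favoured at low temperature.

Step 2
Reactants: 2 (S)-2-methylcyclohex-2-en-1-ol
Product: 3 (1S,2S,6R)-1-methyl-7-oxabicyclo[4.1.0]heptan-2-ol
Conditions: VO(acac)2 (2 mol %), tBuOOH (1.5 equiv), CH2Cl2, 0 → 23 °C
Reagents that add atoms: tert-butyl hydroperoxide, CC(C)(C)OO
Why: Hydroxyl-directed epoxidation; the vanadate ester of the allylic alcohol delivers oxygen to the alkene face syn to the hydroxyl, which sets the C9 oxygen cis to the C10 oxygen.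

Step 3
Reactants: 3 (1S,2S,6R)-1-methyl-7-oxabicyclo[4.1.0]heptan-2-ol
Product: 6 (1S,2R)-2-methylcyclohex-3-ene-1,2-diol, via hydroxy selenide 4 (not isolated), via selenoxide 5 (not isolated)
Conditions: (PhSe)2, NaBH4, EtOH, 23 → 70 °C; then H2O2 (30 %), THF, 0 → 23 °C
Reagents that add atoms: none
Why: Epoxide opening by selenolate and selenoxide syn-elimination; the selenolate attacks the secondary epoxide carbon C8 trans-diaxially and the selenoxide can eliminate only toward C7 (C9 has no hydrogen), so the epoxy alcohol becomes the cis-diol with a tertiary allylic hydroxyl and the C9–O bond is never broken.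

Step 4
Reactants: 6 (1S,2R)-2-methylcyclohex-3-ene-1,2-diol; 7 propanoic anhydride
Product: 8 (1S,2R)-2-hydroxy-2-methylcyclohex-3-en-1-yl propanoate
Conditions: 7 (1.05 equiv), pyridine, 4-dimethylaminopyridine (5 mol %), CH2Cl2, 0 °C
Reagents that add atoms: none
Why: Selective acylation; the secondary hydroxyl reacts far faster than the tertiary one, so one equivalent of anhydride should acylate the C10 oxygen only.

Step 5
Reactants: 8 (1S,2R)-2-hydroxy-2-methylcyclohex-3-en-1-yl propanoate; 9 2-methylpropanoic anhydride
Product: 10 (1S,2R)-2-methyl-2-(2-methylpropanoyloxy)cyclohex-3-en-1-yl propanoate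
Conditions: 9 (3 equiv), Et3N, 4-dimethylaminopyridine (1 equiv), CH2Cl2, 40 °C
Reagents that add atoms: none
Why: Acyl-pyridinium acylation of a tertiary alcohol; no alkoxide is formed, which should suppress 1,2-acyl migration, and the conditions are not ionising for the tertiary allylic centre.

Step 6
Reactants: 10 (1S,2R)-2-methyl-2-(2-methylpropanoyloxy)cyclohex-3-en-1-yl propanoate
Product: 14 2-[(1R,2S)-2-(1-carboxyethyl)-3-methylcyclohex-3-en-1-yl]-2-methylpropanoic acid, via bis(silyl ketene acetal) 11 (not isolated), via mono-rearranged silyl ester 12 (not isolated), via bis(trimethylsilyl) ester 13 (not isolated)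
Conditions: LiN(iPr)2 (2.6 equiv), Me3SiCl–Et3N, THF, −78 → 23 → 60 °C; then 1 M HCl
Reagents that add atoms: none
Why: Two Ireland–Claisen rearrangements in one flask: the tertiary allylic 2-methylpropanoate shifts first (C6–C7, alkene to C8=C9), which makes the propanoate allylic so that it shifts in turn (C2–C8, alkene to C9=C10). Each [3,3] shift is suprafacial, so both new bonds form on the face of the departing oxygens; these are cis, so C7 and C8 are set cis (7R,8S) with the absolute sense taken from C9 and C10 of 10.

Step 7
Reactants: 14 2-[(1R,2S)-2-(1-carboxyethyl)-3-methylcyclohex-3-en-1-yl]-2-methylpropanoic acid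
Product: 15 2-[(1R,2S)-2-(1-methoxy-1-oxopropan-2-yl)-3-methylcyclohex-3-en-1-yl]-2-methylpropanoic acid
Conditions: MeOH, AcCl (0.2 equiv), 0 → 23 °C
Reagents that add atoms: methanol, CO
Why: Fischer esterification; the α-tertiary acid forms its tetrahedral intermediate readily and the α-quaternary, neopentyl-type acid does not, so dilute HCl in methanol should esterify the C3 carboxyl only.

Step 8
Reactants: 15 2-[(1R,2S)-2-(1-methoxy-1-oxopropan-2-yl)-3-methylcyclohex-3-en-1-yl]-2-methylpropanoic acid
Product: 17 methyl 2-[(1S,6R)-2-methyl-6-(2-methyl-1-oxopropan-2-yl)cyclohex-2-en-1-yl]propanoate, via acid chloride 16 (not isolated)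
Conditions: (COCl)2, DMF (cat.), CH2Cl2, 0 → 23 °C; then LiAlH(OtBu)3 (1.05 equiv), THF, −78 °C
Reagents that add atoms: none
Why: Acid chloride formation and reduction with the bulky, mild hydride LiAlH(OtBu)3, which stops at the aldehyde and leaves the methyl ester and the trisubstituted alkene untouched.

Step 9
Reactants: 17 methyl 2-[(1S,6R)-2-methyl-6-(2-methyl-1-oxopropan-2-yl)cyclohex-2-en-1-yl]propanoate
Product: 18 methyl 2-[(1S,6R)-2-methyl-6-(2-methylbut-3-en-2-yl)cyclohex-2-en-1-yl]propanoate
Conditions: Ph3PCH3Br, KOtBu, THF, 0 °C
Reagents that add atoms: methylenetriphenylphosphorane (from methyltriphenylphosphonium bromide), C=P(c1ccccc1)(c1ccccc1)c1ccccc1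
Why: Wittig methylenation of a non-enolisable neopentyl aldehyde; it turns C5 into the alkene carbon needed for ring closure.

Step 10
Reactants: 18 methyl 2-[(1S,6R)-2-methyl-6-(2-methylbut-3-en-2-yl)cyclohex-2-en-1-yl]propanoate
Product: 19 N-methoxy-N-methyl-2-[(1S,6R)-2-methyl-6-(2-methylbut-3-en-2-yl)cyclohex-2-en-1-yl]propanamide
Conditions: MeNH(OMe)·HCl, iPrMgCl, THF, −20 → 0 °C
Reagents that add atoms: N,O-dimethylhydroxylamine hydrochloride, CNOC.Cl
Why: Ester to Weinreb amide with the magnesium amide of N,O-dimethylhydroxylamine; epimerisation at C2 is of no consequence.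

Step 11
Reactants: 19 N-methoxy-N-methyl-2-[(1S,6R)-2-methyl-6-(2-methylbut-3-en-2-yl)cyclohex-2-en-1-yl]propanamide; 20 vinylmagnesium bromide
Product: 21 4-[(1S,6R)-2-methyl-6-(2-methylbut-3-en-2-yl)cyclohex-2-en-1-yl]pent-1-en-3-one
Conditions: 20 (2 equiv), THF, 0 °C; inverse quench into cold 1 M HCl
Reagents that add atoms: none
Why: Grignard addition to a Weinreb amide stops at the ketone through the chelated tetrahedral intermediate; the acidic inverse quench prevents conjugate addition of the released amine to the vinyl ketone.

Step 12
Reactants: 21 4-[(1S,6R)-2-methyl-6-(2-methylbut-3-en-2-yl)cyclohex-2-en-1-yl]pent-1-en-3-one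
Product: 22 (7R,8S)-2,6,6,9-tetramethylbicyclo[5.4.0]undeca-4,9-dien-3-one (cis-fused; locants of the problem section)
Conditions: second-generation Hoveyda–Grubbs catalyst RuCl2(H2IMes)(=CH-C6H4-2-OiPr) (5 mol %), toluene (5 mM), 80 °C
Reagents that add atoms: none
Why: Ring-closing metathesis of the vinyl ketone with the monosubstituted alkene; the cis arrangement on the six-membered ring and the gem-dimethyl group favour closure of the cycloheptenone, and the trisubstituted ring alkene is inert.

Step 13
Reactants: 22 (7R,8S)-2,6,6,9-tetramethylbicyclo[5.4.0]undeca-4,9-dien-3-one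
Product: 23 (7R,8S)-2,6,6,9-tetramethylbicyclo[5.4.0]undeca-4,9-diene-3,11-dione (cis-fused)
Conditions: CrO3, 3,5-dimethylpyrazole, CH2Cl2, −20 °C
Reagents that add atoms: chromium trioxide, O=[Cr](=O)=O
Why: Allylic oxidation with the CrO3–3,5-dimethylpyrazole complex; C11 is the only allylic methylene (C8–H is tertiary and shielded, C6 is quaternary), and oxidation next to the unsubstituted alkene carbon gives the β-methyl enone.

Step 14
Reactants: 23 (7R,8S)-2,6,6,9-tetramethylbicyclo[5.4.0]undeca-4,9-diene-3,11-dione
Product: 25 (1R,2R,7S,8R)-tricyclic dienedione with the C1–C2 bond closed (3-oxo-4-ene and 11-oxo-9-ene), via dilithium bis-enolate 24 (not isolated)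
Conditions: LiN(iPr)2 (2.4 equiv), THF, −78 → −40 °C; then FeCl3 (2.3 equiv) in DMF, −78 → 0 °C; high dilution
Reagents that add atoms: none
Why: Two equivalents of LiN(iPr)2 remove the only kinetically accessible protons, C1–H (α′ of the cyclohexenone) and C2–H (α′ of the cycloheptenone, whose γ-carbon C6 is quaternary), to give 24. FeCl3 (trivalent iron) oxidises one enolate to an α-keto radical, which adds to the neighbouring enolate, and a second electron transfer from the resulting ketyl gives the 1,4-diketone. The closest known reaction type is the intramolecular oxidative coupling of ketone and ester bis-enolates with FeCl3, CuCl2 or I2, which closes small rings including cyclobutanes; a bridged cyclobutane with a quaternary carbon extends that precedent. The four-membered ring closes in a 4-exo-trig sense (the attacked enolate C=C lies outside the new ring), and the same bond completes the bicyclo[3.1.1]heptenone. C1 and C2 need no outside control: the cis fusion at C7/C8 holds both enolate carbons on one face, so the bond can form only there, which puts C1–H and the C2 methyl on the outer face and erases the C2 mixture. The step needs double α′-deprotonation and intramolecular coupling; the first is secured by a kinetic base at low temperature and the blocked γ-position, the second by the 1,4 relationship and dilution.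

Step 15
Reactants: 25 (1R,2R,7S,8R)-tricyclic dienedione
Product: 27 (1R,2R,5R,7S,8R)-5-hydroxy tricyclic 3,11-dione (C9=C10 retained), via C5 pinacol boronate 26 (not isolated)
Conditions: CuCl (5 mol %), NaOtBu (10 mol %), (R,SP)-Josiphos (6 mol %), B2pin2 (1.2 equiv), MeOH (2 equiv), THF, 23 °C; then NaBO3·4H2O, THF–H2O, 23 °C
Reagents that add atoms: sodium perborate, [Na+].[O-]OB=O
Why: Copper-catalysed conjugate borylation, then oxidation with retention; the cis-disubstituted cycloheptenone reacts and the β,β-disubstituted bridged enone does not. The two faces of C4=C5 are locally equivalent, so the chiral phosphine decides, and boron should be delivered syn to C8 (5R).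

Step 16
Reactants: 27 (1R,2R,5R,7S,8R)-5-hydroxy tricyclic 3,11-dione; 28 3-methylbutanal
Product: 29 (1R,2R,3R,5R,7S,8R)-3-hydroxy-11-oxo tricyclic 9-en-5-yl 3-methylbutanoate
Conditions: 28 (6 equiv), SmI2 (0.3 equiv), THF, −10 °C
Reagents that add atoms: none
Why: Evans–Tishchenko reduction; the C5 hydroxyl forms a samarium hemiacetal with 28 and passes its hydride intramolecularly to the same face of the C3 ketone, which gives the anti-1,3-diol with C5 already esterified and C3–OH free. The enone has no directing hydroxyl and should be left alone.

Step 17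
Reactants: 29 (1R,2R,3R,5R,7S,8R)-3-hydroxy-11-oxo tricyclic 9-en-5-yl 3-methylbutanoate; 30 3-methylbut-2-enoyl chloride
Product: 31 CNP0335239.1, the (1R,2R,3R,5R,7S,8R)-3-(3-methylbut-2-enoyloxy)-5-(3-methylbutanoyloxy) tricyclic 9-en-11-one
Conditions: 30 (3 equiv), pyridine, 4-dimethylaminopyridine (0.2 equiv), CH2Cl2, 0 → 35 °C
Reagents that add atoms: none
Why: Acyl-pyridinium acylation of the remaining neopentyl alcohol; pyridine in place of a trialkylamine limits vinylketene formation and deconjugation of the senecioyl group, and the trans-1,3 arrangement disfavours acyl migration.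

## Compound list

1 | 2-methylcyclohex-2-en-1-one | CC1=CCCCC1=O | starting material
2 | (S)-2-methylcyclohex-2-en-1-ol | CC1=CCCC[C@@H]1O | intermediate
3 | (1S,2S,6R)-1-methyl-7-oxabicyclo[4.1.0]heptan-2-ol (epoxide cis to hydroxyl) | C[C@@]12O[C@@H]1CCC[C@@H]2O | intermediate
4 | (1S,2S,3S)-2-methyl-3-(phenylselanyl)cyclohexane-1,2-diol | C[C@@]1(O)[C@@H]([Se]c2ccccc2)CCC[C@@H]1O | intermediate
5 | (1S,2S,3S)-2-methyl-3-(phenylseleninyl)cyclohexane-1,2-diol | C[C@@]1(O)[C@@H]([Se](=O)c2ccccc2)CCC[C@@H]1O | intermediate
6 | (1S,2R)-2-methylcyclohex-3-ene-1,2-diol (cis-diol) | C[C@@]1(O)C=CCC[C@@H]1O | intermediate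
7 | propanoic anhydride | CCC(=O)OC(=O)CC | starting material
8 | (1S,2R)-2-hydroxy-2-methylcyclohex-3-en-1-yl propanoate | CCC(=O)O[C@H]1CCC=C[C@@]1(C)O | intermediate
9 | 2-methylpropanoic anhydride | CC(C)C(=O)OC(=O)C(C)C | starting material
10 | (1S,2R)-2-methyl-2-(2-methylpropanoyloxy)cyclohex-3-en-1-yl propanoate | CCC(=O)O[C@H]1CCC=C[C@@]1(C)OC(=O)C(C)C | intermediate
11 | bis(trimethylsilyl ketene acetal) of 10 | CC=C(O[Si](C)(C)C)O[C@H]1CCC=C[C@@]1(C)OC(O[Si](C)(C)C)=C(C)C | intermediate
12 | trimethylsilyl 2-methyl-2-[(1R,4S)-3-methyl-4-{[1-(trimethylsilyloxy)prop-1-en-1-yl]oxy}cyclohex-2-en-1-yl]propanoate | CC=C(O[Si](C)(C)C)O[C@H]1CC[C@@H](C(C)(C)C(=O)O[Si](C)(C)C)C=C1C | intermediate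
13 | bis(trimethylsilyl) ester of 14 | CC1=CCC[C@@H](C(C)(C)C(=O)O[Si](C)(C)C)[C@H]1C(C)C(=O)O[Si](C)(C)C | intermediate
14 | 2-[(1R,2S)-2-(1-carboxyethyl)-3-methylcyclohex-3-en-1-yl]-2-methylpropanoic acid (C2 open) | CC1=CCC[C@@H](C(C)(C)C(=O)O)[C@H]1C(C)C(=O)O | intermediate
15 | 2-[(1R,2S)-2-(1-methoxy-1-oxopropan-2-yl)-3-methylcyclohex-3-en-1-yl]-2-methylpropanoic acid | CC1=CCC[C@@H](C(C)(C)C(=O)O)[C@H]1C(C)C(=O)OC | intermediate
16 | acid chloride of 15 | CC1=CCC[C@@H](C(C)(C)C(Cl)=O)[C@H]1C(C)C(=O)OC | intermediate
17 | methyl 2-[(1S,6R)-2-methyl-6-(2-methyl-1-oxopropan-2-yl)cyclohex-2-en-1-yl]propanoate | CC1=CCC[C@@H](C(C)(C)C=O)[C@H]1C(C)C(=O)OC | intermediate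
18 | methyl 2-[(1S,6R)-2-methyl-6-(2-methylbut-3-en-2-yl)cyclohex-2-en-1-yl]propanoate | CC1=CCC[C@@H](C(C)(C)C=C)[C@H]1C(C)C(=O)OC | intermediate
19 | N-methoxy-N-methyl-2-[(1S,6R)-2-methyl-6-(2-methylbut-3-en-2-yl)cyclohex-2-en-1-yl]propanamide | CC1=CCC[C@@H](C(C)(C)C=C)[C@H]1C(C)C(=O)N(C)OC | intermediate
20 | vinylmagnesium bromide | C=C[Mg]Br | starting material
21 | 4-[(1S,6R)-2-methyl-6-(2-methylbut-3-en-2-yl)cyclohex-2-en-1-yl]pent-1-en-3-one | CC1=CCC[C@@H](C(C)(C)C=C)[C@H]1C(C)C(=O)C=C | intermediate
22 | (7R,8S)-2,6,6,9-tetramethylbicyclo[5.4.0]undeca-4,9-dien-3-one, cis-fused (locants of the problem section; C2 open) | O=C1C=CC(C)(C)[C@@H]2CCC=C(C)[C@@H]2C1C | intermediate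
23 | (7R,8S)-2,6,6,9-tetramethylbicyclo[5.4.0]undeca-4,9-diene-3,11-dione, cis-fused (C2 open) | O=C1C=CC(C)(C)[C@@H]2CC(=O)C=C(C)[C@@H]2C1C | intermediate
24 | dilithium C1(11),C2(3)-bis-enolate of 23 | [Li]OC1=C(C)[C@H]2C(C)=CC(O[Li])=C[C@H]2C(C)(C)C=C1 | intermediate
25 | (1R,2R,7S,8R)-tricyclic dienedione: cyclobutane C1–C2–C8–C7, 3-oxo-4-ene in the seven-membered ring, 11-oxo-9-ene in the six-membered ring | O=C1C=CC(C)(C)[C@@H]2[C@H]3C(=O)C=C(C)[C@@H]2[C@]31C | intermediate
26 | (5R)-5-(4,4,5,5-tetramethyl-1,3,2-dioxaborolan-2-yl)-4,5-dihydro derivative of 25 | O=C1C[C@@H](B2OC(C)(C)C(C)(C)O2)C(C)(C)[C@@H]2[C@H]3C(=O)C=C(C)[C@@H]2[C@]31C | intermediate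
27 | (1R,2R,5R,7S,8R)-5-hydroxy tricyclic 3,11-dione with C9=C10 (hydroxyl syn to C8) | O=C1C[C@@H](O)C(C)(C)[C@@H]2[C@H]3C(=O)C=C(C)[C@@H]2[C@]31C | intermediate
28 | 3-methylbutanal | CC(C)CC=O | starting material
29 | (1R,2R,3R,5R,7S,8R)-3-hydroxy-11-oxo tricyclic 9-en-5-yl 3-methylbutanoate (C3–OH syn to C1, anti to C5–O) | O[C@@H]1C[C@@H](OC(=O)CC(C)C)C(C)(C)[C@@H]2[C@H]3C(=O)C=C(C)[C@@H]2[C@]31C | intermediate
30 | 3-methylbut-2-enoyl chloride | CC(C)=CC(=O)Cl | starting material
31 | CNP0335239.1: (1R,2R,3R,5R,7S,8R)-3-(3-methylbut-2-enoyloxy)-5-(3-methylbutanoyloxy) tricyclic 9-en-11-one | CC(C)=CC(=O)O[C@@H]1C[C@@H](OC(=O)CC(C)C)C(C)(C)[C@@H]2[C@H]3C(=O)C=C(C)[C@@H]2[C@]31C | target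

## Step count and least certain steps

Total step count: 17. Longest linear sequence: 17 steps (1 → 31); the other numbered starting materials (7, 9, 20, 28, 30) each enter in a single step.

**Step 14 (key step).** The most likely failure is that the α-keto radical is intercepted before C1 and C2 reach bonding distance, by chlorine transfer from iron, hydrogen abstraction or intermolecular coupling. The closure builds a bridged cyclobutane with a quaternary carbon and is slower than the monocyclic precedents. Fallback: a polar, two-stage closure of the same bond, setting out from 23. Selective mono-enolisation at the more acidic, less hindered C1 (LiN(SiMe3)2, Me3SiCl, −78 °C) should give the C11 trimethylsilyl dienol ether F1. N-Bromosuccinimide should brominate C1 from the convex face to give the α′-bromo enone F2. KN(SiMe3)2 then deprotonates C2, and the enolate displaces bromide with inversion (4-exo-tet enolate alkylation), which returns to the route at 25.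

**Step 6.** The second shift must form a bond next to the new quaternary group. The likely failure is an incomplete second rearrangement, or decomposition of the remaining silyl ketene acetal (C-silylation, ketene loss) at the temperature it needs. Fallback: the two shifts are run separately with the C10 oxygen masked, setting out from 6. Silylation of the secondary hydroxyl (tBuMe2SiCl, imidazole) gives F3, and acylation with 9 gives the tertiary ester F4. LiN(iPr)2 and Me3SiCl give ketene acetal F5, which rearranges to silyl ester F6. Work-up with Bu4NF frees hydroxy acid F7, and acylation with 7 gives propanoate F8. A second, separately optimised enolisation–silylation (excess LiN(iPr)2, Me3SiCl) returns to the route at 12 and hence 13 and 14.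

**Step 15.** The β-carbon is neopentyl, so conjugate borylation may be slow, and an unselective background pathway would erode the facial selectivity that only the ligand provides. Fallback: oxygen is introduced as a nucleophile, setting out from 25. tBuOOH and DBU should epoxidise the less hindered cycloheptenone to epoxy ketone F9 (both faces). SmI2 in THF–MeOH at −90 °C opens the α-carbon–oxygen bond to give 27 and its C5 epimer F10, which are separated. F10 is returned to 25 by base-induced dehydration (DBU, warm), and the route is rejoined at 27.

**Step 16.** Hemiacetal formation at a neopentyl carbinol and hydride transfer to a ketone flanked by the quaternary C2 may be slow. Retro-aldol opening of 27 or aldol reactions of 28 could then compete. Fallback: setting out from 27, the C5 hydroxyl is acylated with 3-methylbutanoyl chloride and 4-dimethylaminopyridine to give keto ester F11. Reduction with (S)-2-methyl-CBS-oxazaborolidine and BH3·SMe2 sets C3 under reagent control (quaternary C2 as the large group) and also reduces C11, giving diol F12. MnO2 re-oxidises only the allylic C11 carbinol and returns to the route at 29.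

**Step 13.** Regioselectivity may be lost through attack at the tertiary allylic C8–H, which leads to a transposed, tetrasubstituted enone and destroys the C8 centre, or through over-oxidation. Fallback: a regiospecific three-operation sequence setting out from 22. A peracid (3-chloroperbenzoic acid) epoxidises the electron-rich C9=C10 alkene only, giving F13. Sodium benzeneselenolate opens it at C10 to hydroxy selenide F14 (its addition to the enone is reversible). H2O2 gives selenoxide F15, which eliminates toward C11 to the tertiary allylic alcohol F16. Pyridinium chlorochromate, [C5H5NH][CrO3Cl], effects oxidative 1,3-transposition and returns to the route at 23.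

## Further compounds

F1 | step 14 | C11 trimethylsilyl dienol ether of 23 (C1=C11) | O=C1C=CC(C)(C)[C@@H]2C=C(O[Si](C)(C)C)C=C(C)[C@@H]2C1C
F2 | step 14 | 1-bromo derivative of 23 (bromine on the convex face) | O=C1C=CC(C)(C)[C@@H]2[C@@H](Br)C(=O)C=C(C)[C@@H]2C1C
F3 | step 6 | (1R,6S)-6-(tert-butyldimethylsilyloxy)-1-methylcyclohex-2-en-1-ol | CC(C)(C)[Si](C)(C)O[C@H]1CCC=C[C@@]1(C)O
F4 | step 6 | 2-methylpropanoate of F3 | CC(C)(C)[Si](C)(C)O[C@H]1CCC=C[C@@]1(C)OC(=O)C(C)C
F5 | step 6 | trimethylsilyl ketene acetal of F4 | CC(C)(C)[Si](C)(C)O[C@H]1CCC=C[C@@]1(C)OC(O[Si](C)(C)C)=C(C)C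
F6 | step 6 | trimethylsilyl 2-[(1R,4S)-4-(tert-butyldimethylsilyloxy)-3-methylcyclohex-2-en-1-yl]-2-methylpropanoate | CC(C)(C)[Si](C)(C)O[C@H]1CC[C@@H](C(C)(C)C(=O)O[Si](C)(C)C)C=C1C
F7 | step 6 | 2-[(1R,4S)-4-hydroxy-3-methylcyclohex-2-en-1-yl]-2-methylpropanoic acid | O[C@H]1CC[C@@H](C(C)(C)C(=O)O)C=C1C
F8 | step 6 | 2-methyl-2-[(1R,4S)-3-methyl-4-(propanoyloxy)cyclohex-2-en-1-yl]propanoic acid | CCC(=O)O[C@H]1CC[C@@H](C(C)(C)C(=O)O)C=C1C
F9 | step 15 | 4,5-epoxide of 25 (both faces) | O=C1C2OC2C(C)(C)[C@@H]2[C@H]3C(=O)C=C(C)[C@@H]2[C@]31C
F10 | step 15 | C5 epimer of 27 | O=C1C[C@H](O)C(C)(C)[C@@H]2[C@H]3C(=O)C=C(C)[C@@H]2[C@]31C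
F11 | step 16 | 3-methylbutanoate of 27 | O=C1C[C@@H](OC(=O)CC(C)C)C(C)(C)[C@@H]2[C@H]3C(=O)C=C(C)[C@@H]2[C@]31C
F12 | step 16 | (3R)-3,11-dihydroxy tricyclic 9-en-5-yl 3-methylbutanoate (C11 carbinol open) | O[C@@H]1C[C@@H](OC(=O)CC(C)C)C(C)(C)[C@@H]2[C@H]3C(O)C=C(C)[C@@H]2[C@]31C
F13 | step 13 | 9,10-epoxide of 22 (either face) | O=C1C=CC(C)(C)[C@@H]2CCC3OC3(C)[C@@H]2C1C
F14 | step 13 | 9-hydroxy-10-(phenylselanyl) derivative of 22 | O=C1C=CC(C)(C)[C@@H]2CCC([Se]c3ccccc3)C(C)(O)[C@@H]2C1C
F15 | step 13 | selenoxide of F14 | O=C1C=CC(C)(C)[C@@H]2CCC([Se](=O)c3ccccc3)C(C)(O)[C@@H]2C1C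
F16 | step 13 | 9-hydroxy-10-ene tertiary allylic alcohol | O=C1C=CC(C)(C)[C@@H]2CC=CC(C)(O)[C@@H]2C1C
A1 | alternative 1 | bicyclo[3.1.1]hept-2-en-6-one with the C3-silyloxy prenyl arm on C2 | CC(C)=CC[C@@H](O[Si](C)(C)C(C)(C)C)[C@@]1(C)[C@@H]2CC=C(C)[C@H]1C2=O
A2 | alternative 1 | 8-silyloxy trienoyl chloride | CC(C)=CC[C@@H](O[Si](C)(C)C(C)(C)C)/C(C)=C/CCC(C)=CC(=O)Cl
A3 | alternative 1 | vinylketene from A2 | CC(C)=CC[C@@H](O[Si](C)(C)C(C)(C)C)/C(C)=C/CC=C(C)C=C=O
A4 | alternative 2 | tricyclic cyclohept-2-enone with C11 dioxolane | O=C1C=CC(C)(C)[C@@H]2[C@H]3C4(OCCO4)C[C@@H](C)[C@@H]2[C@]31C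
A5 | alternative 2 | copaane-type nor-ketone | O=C1CC(C)(C)[C@@H]2[C@H]3C4(OCCO4)C[C@@H](C)[C@@H]2[C@]31C
A6 | alternative 3 | α-longipinene | C1CCC(C)(C)[C@@H]2[C@H]3CC=C(C)[C@@H]2[C@]31C
A7 | alternative 3 | (2E,6E)-farnesyl diphosphate | CC(C)=CCC/C(C)=C/CC/C(C)=C/COP(=O)(O)OP(=O)(O)O
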